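**Plan**

1. Prostanoid numbering is used: C1 is the ester carbon, C4 the acetoxy carbon of the upper chain, C8–C12 the ring (C9 ketone, C12 acetoxy carbon), C13–C20 the dienyl chain.
2. Retrosynthesis: the C12 acetate and the C7=C8 olefin are cut first (aldol condensation), giving a 4-hydroxy-4-dienylcyclopent-2-enone and a (Z)-enal; then the ring bond C8–C12 is cut.
3. Enabling feature: the 4-oxygenated cyclopent-2-enone (C9=O, cis C10=C11, tertiary carbinol C12, methylene C8) is a rearranged furan. C9–C12 plus the ketone oxygen are a 2,5-disubstituted furan and C8 is its hydroxymethyl carbon (Piancatelli retron).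
4. Forward: diyne coupling and Lindlar reduction give the skipped (Z,Z)-dienyl bromide, which alkylates a lithiated furfural acetal. Reduction gives the furfuryl alcohol, acid-catalysed rearrangement in water builds the only ring, and aldol addition of the enal followed by acetylation–elimination attaches the upper chain.
5. Stereochemistry: C12 comes from a chiral Brønsted acid in the rearrangement, C4 from asymmetric transfer hydrogenation of an ynone, the three Z olefins from Lindlar semihydrogenations, and 7E from the thermodynamic preference in the E1cB elimination.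

Key step: step 6

Assumption: step 6 is written for the enantiomer of the acid that gives the configuration drawn. The (R,R)-configured Ru catalyst in step 9 is taken to give the configuration drawn; if its sense of induction proves opposite, the enantiomeric catalyst is used.

**Route**

Step 1
Reactants: 1 prop-2-yn-1-ol; 2 1-bromopent-2-yne
Product: 3 octa-2,5-diyn-1-ol
Conditions: CuI, NaI, K2CO3, DMF, rt
Reagents that add atoms: none
Why: Copper-mediated coupling of a terminal alkyne with a propargylic bromide (SN2 displacement by the copper acetylide) is the standard entry to skipped diynes and tolerates the free hydroxyl.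

Step 2
Reactants: 3 octa-2,5-diyn-1-ol
Product: 4 (2Z,5Z)-octa-2,5-dien-1-ol
Conditions: H2 (1 atm), Pd/CaCO3 poisoned with Pb(OAc)2, quinoline, EtOAc, rt
Reagents that add atoms: none
Why: Lindlar semihydrogenation adds hydrogen syn to each triple bond, so both new olefins should be Z, and quinoline holds back over-reduction.

Step 3
Reactants: 4 (2Z,5Z)-octa-2,5-dien-1-ol
Product: 5 (2Z,5Z)-1-bromoocta-2,5-diene
Conditions: CBr4, PPh3, CH2Cl2, 0 °C
Reagents that add atoms: tetrabromomethane, BrC(Br)(Br)Br
Why: Appel bromination of a primary allylic alcohol proceeds by SN2 displacement of the oxyphosphonium group at low temperature, without allylic transposition or loss of Z geometry.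

Step 4
Reactants: 6 2-(furan-2-yl)-1,3-dioxolane; 5 (2Z,5Z)-1-bromoocta-2,5-diene
Product: 9 5-[(2Z,5Z)-octa-2,5-dien-1-yl]furan-2-carbaldehyde, via lithiated acetal 7 (not isolated), via alkylated acetal 8 (not isolated)
Conditions: n-BuLi, THF, −78 °C; 5, −78 to 0 °C; then 1 M HCl, THF, rt
Reagents that add atoms: water, O
Why: Furan acetals are lithiated at the free α-position, the furyllithium displaces the primary allylic bromide in SN2 fashion with both Z olefins retained, and dilute acid in the work-up hydrolyses the acetal to the aldehyde.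

Step 5
Reactants: 9 5-[(2Z,5Z)-octa-2,5-dien-1-yl]furan-2-carbaldehyde
Product: 10 {5-[(2Z,5Z)-octa-2,5-dien-1-yl]furan-2-yl}methanol
Conditions: NaBH4, MeOH, 0 °C
Reagents that add atoms: none
Why: Borohydride 1,2-reduction of the aryl aldehyde is fast at 0 °C, so the doubly activated methylene and the skipped diene should not migrate.

Step 6
Reactants: 10 {5-[(2Z,5Z)-octa-2,5-dien-1-yl]furan-2-yl}methanol
Product: 12 (4R)-4-hydroxy-4-[(2Z,5Z)-octa-2,5-dien-1-yl]cyclopent-2-en-1-one, via hydroxypentadienyl cation 11 (not isolated)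
Conditions: 3,3'-bis(2,4,6-triisopropylphenyl)-1,1'-binaphthalene-2,2'-diyl N-triflylphosphoramide (10 mol %, the enantiomer that gives the (4R)-alcohol), H2O (5 equiv), CHCl3, 40 °C
Reagents that add atoms: water, O
Why: Proposed new method: the strong chiral acid ionizes 10 to the 5-alkylfurfuryl cation (a 2-methylene-2H-furanium ion), water adds at the alkylated ring carbon (future C12), the hemiketal opens to the O-protonated (Z)-enedione enol 11, and this 2,5-dihydroxypentadienyl cation closes between its CH2 terminus (C8) and its carbinol terminus (C12), proton loss then giving the enone; the closest known reaction types are the racemic Piancatelli rearrangement of 5-methyl-2-furylcarbinols promoted by ZnCl2 or Dy(OTf)3 and the enantioselective aza-Piancatelli rearrangements and Nazarov cyclizations catalysed by chiral phosphoric acids and N-triflylphosphoramides, so only the combination of water as nucleophile, a primary carbinol and enantiocontrol at a fully substituted carbon is new. The ring C8–C9–C10–C11–C12 is closed by a thermal conrotatory 4π electrocyclization of the pentadienyl cation, whose termini are held within bonding distance by the cis C10=C11 geometry inherited from the furan. The single new stereocenter C12 is set by the helical sense in which the U-shaped cation twists before closure, and this should be dictated by the chiral phosphoramide anion, held as a contact ion pair by hydrogen bonds to the C12 and C9 hydroxyls while its triisopropylphenyl groups block one of the two conrotatory modes. The step needs water to attack the ring carbon and not the exocyclic carbon (attack there only returns 10), and it needs chemoselectivity over the skipped diene and over furan oligomerization; the 5-alkyl group blocks the position through which furfuryl cations polymerize and stabilizes the cation enough for ionization at 40 °C, conditions under which isolated Z olefins are not protonated.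

Step 7
Reactants: 12 (4R)-4-hydroxy-4-[(2Z,5Z)-octa-2,5-dien-1-yl]cyclopent-2-en-1-one
Product: 13 (4R)-4-[(2Z,5Z)-octa-2,5-dien-1-yl]-4-[(trimethylsilyl)oxy]cyclopent-2-en-1-one
Conditions: Me3SiCl, imidazole, DMF, rt
Reagents that add atoms: chlorotrimethylsilane, C[Si](C)(C)Cl
Why: Silylation of the tertiary alcohol under mild, non-enolizing conditions masks the acidic proton so that one equivalent of base can later form the C8 enolate cleanly.

Step 8
Reactants: 14 tert-butyldimethyl(prop-2-yn-1-yloxy)silane; 15 methyl 4-chloro-4-oxobutanoate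
Product: 16 methyl 7-[(tert-butyldimethylsilyl)oxy]-4-oxohept-5-ynoate
Conditions: PdCl2(PPh3)2 (2 mol %), CuI (4 mol %), Et3N, THF, rt
Reagents that add atoms: none
Why: Acyl Sonogashira coupling (oxidative addition of zerovalent palladium into the acid chloride, transfer of the copper acetylide, reductive elimination) gives the ynone directly and leaves the methyl ester and silyl ether untouched.

Step 9
Reactants: 16 methyl 7-[(tert-butyldimethylsilyl)oxy]-4-oxohept-5-ynoate
Product: 17 methyl (4R)-7-[(tert-butyldimethylsilyl)oxy]-4-hydroxyhept-5-ynoate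
Conditions: RuCl(p-cymene)[(R,R)-N-(p-toluenesulfonyl)-1,2-diphenylethylenediamine] (1 mol %), i-PrOH, rt
Reagents that add atoms: none
Why: Noyori asymmetric transfer hydrogenation of an alkynyl ketone, in which the alkynyl group plays the π-substituent in the six-membered hydride-transfer transition state, should give the (R)-propargylic alcohol with the (R,R)-catalyst, and neutral 2-propanol at room temperature limits lactonization.

Step 10
Reactants: 17 methyl (4R)-7-[(tert-butyldimethylsilyl)oxy]-4-hydroxyhept-5-ynoate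
Product: 18 methyl (4R)-4-acetoxy-7-[(tert-butyldimethylsilyl)oxy]hept-5-ynoate
Conditions: Ac2O, pyridine, 4-(dimethylamino)pyridine (cat.), CH2Cl2, 0 °C
Reagents that add atoms: acetic anhydride, CC(=O)OC(C)=O
Why: Nucleophile-catalysed acetylation, run without delay, installs the C4 acetate of the target and blocks γ-lactonization while leaving the stereocenter untouched.

Step 11
Reactants: 18 methyl (4R)-4-acetoxy-7-[(tert-butyldimethylsilyl)oxy]hept-5-ynoate
Product: 19 methyl (4R)-4-acetoxy-7-hydroxyhept-5-ynoate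
Conditions: HF·pyridine, THF, 0 °C to rt
Reagents that add atoms: none
Why: Fluoride cleavage of the primary silyl ether under buffered acidic conditions leaves both esters intact.

Step 12
Reactants: 19 methyl (4R)-4-acetoxy-7-hydroxyhept-5-ynoate
Product: 20 methyl (4R,5Z)-4-acetoxy-7-hydroxyhept-5-enoate
Conditions: H2 (1 atm), Pd/CaCO3 poisoned with Pb(OAc)2, quinoline, EtOAc, rt
Reagents that add atoms: none
Why: Lindlar semihydrogenation (syn delivery of H2) sets the 5Z olefin, and the quinoline-poisoned catalyst should not hydrogenolyse the propargylic acetate.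

Step 13
Reactants: 20 methyl (4R,5Z)-4-acetoxy-7-hydroxyhept-5-enoate
Product: 21 methyl (4R,5Z)-4-acetoxy-7-oxohept-5-enoate
Conditions: Dess–Martin periodinane, NaHCO3, CH2Cl2, 0 °C; used at once
Reagents that add atoms: none
Why: Dess–Martin oxidation of the (Z)-allylic alcohol under buffered, non-basic conditions should give the (Z)-enal without Z-to-E isomerization.

Step 14
Reactants: 13 (4R)-4-[(2Z,5Z)-octa-2,5-dien-1-yl]-4-[(trimethylsilyl)oxy]cyclopent-2-en-1-one; 21 methyl (4R,5Z)-4-acetoxy-7-oxohept-5-enoate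
Product: 24 methyl (4R,5Z)-4-acetoxy-7-hydroxy-7-{(5S)-5-hydroxy-5-[(2Z,5Z)-octa-2,5-dien-1-yl]-2-oxocyclopent-3-en-1-yl}hept-5-enoate (mixture of epimers at C7 and C8), via lithium enolate 22 (not isolated), via silylated lithium aldolate 23 (not isolated)
Conditions: LiN(i-Pr)2, THF, −78 °C; 21, −78 °C; then 1 M HCl, THF, 0 °C
Reagents that add atoms: none
Why: Kinetic deprotonation at C8, the only enolizable position because C12 is quaternary, gives the cross-conjugated lithium enolate, which adds to the aldehyde carbonyl at −78 °C (directed aldol addition); the C7 and C8 stereocenters are lost in the next step, the dilute acid work-up removes the trimethylsilyl group, and the ring carbinol keeps its spatial arrangement (the descriptor changes from R to S only through the priority rules).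

Step 15
Reactants: 24 methyl (4R,5Z)-4-acetoxy-7-hydroxy-7-{(5S)-5-hydroxy-5-[(2Z,5Z)-octa-2,5-dien-1-yl]-2-oxocyclopent-3-en-1-yl}hept-5-enoate
Product: 27 methyl (4R,5Z,7E)-4-acetoxy-7-{(5S)-5-acetoxy-5-[(2Z,5Z)-octa-2,5-dien-1-yl]-2-oxocyclopent-3-en-1-ylidene}hept-5-enoate, via C7 acetate 25 (not isolated), via dienone alcohol 26 (not isolated)
Conditions: Ac2O (excess), Et3N, 4-(dimethylamino)pyridine, CH2Cl2, 0 °C to rt
Reagents that add atoms: acetic anhydride, CC(=O)OC(C)=O
Why: Acetylation of the C7 hydroxyl triggers E1cB β-elimination to the cross-conjugated dienone, in which the thermodynamically preferred 7E geometry should prevail and the 5Z olefin is carried over from 21, and nucleophile-catalysed acetylation of the tertiary C12 alcohol then completes the target.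

**Compound list**

1 | prop-2-yn-1-ol | C#CCO | starting material
2 | 1-bromopent-2-yne | CCC#CCBr | starting material
3 | octa-2,5-diyn-1-ol | CCC#CCC#CCO | intermediate
4 | (2Z,5Z)-octa-2,5-dien-1-ol | CC/C=C\C/C=C\CO | intermediate
5 | (2Z,5Z)-1-bromoocta-2,5-diene | CC/C=C\C/C=C\CBr | intermediate
6 | 2-(furan-2-yl)-1,3-dioxolane | c1coc(c1)C1OCCO1 | starting material
7 | [5-(1,3-dioxolan-2-yl)furan-2-yl]lithium (formed in the flask) | [Li]c1ccc(o1)C1OCCO1 | intermediate
8 | 2-{5-[(2Z,5Z)-octa-2,5-dien-1-yl]furan-2-yl}-1,3-dioxolane (formed in the flask) | CC/C=C\C/C=C\Cc1ccc(o1)C1OCCO1 | intermediate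
9 | 5-[(2Z,5Z)-octa-2,5-dien-1-yl]furan-2-carbaldehyde | CC/C=C\C/C=C\Cc1ccc(C=O)o1 | intermediate
10 | {5-[(2Z,5Z)-octa-2,5-dien-1-yl]furan-2-yl}methanol | CC/C=C\C/C=C\Cc1ccc(CO)o1 | intermediate
11 | O-protonated (3Z,7Z,10Z)-2-hydroxytrideca-1,3,7,10-tetraen-5-one, the 2,5-dihydroxypentadienyl cation (formed in the flask) | CC/C=C\C/C=C\CC(=[OH+])/C=C\C(O)=C | intermediate
12 | (4R)-4-hydroxy-4-[(2Z,5Z)-octa-2,5-dien-1-yl]cyclopent-2-en-1-one | CC/C=C\C/C=C\C[C@]1(O)C=CC(=O)C1 | intermediate
13 | (4R)-4-[(2Z,5Z)-octa-2,5-dien-1-yl]-4-[(trimethylsilyl)oxy]cyclopent-2-en-1-one | CC/C=C\C/C=C\C[C@]1(O[Si](C)(C)C)C=CC(=O)C1 | intermediate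
14 | tert-butyldimethyl(prop-2-yn-1-yloxy)silane | C#CCO[Si](C)(C)C(C)(C)C | starting material
15 | methyl 4-chloro-4-oxobutanoate | COC(=O)CCC(Cl)=O | starting material
16 | methyl 7-[(tert-butyldimethylsilyl)oxy]-4-oxohept-5-ynoate | COC(=O)CCC(=O)C#CCO[Si](C)(C)C(C)(C)C | intermediate
17 | methyl (4R)-7-[(tert-butyldimethylsilyl)oxy]-4-hydroxyhept-5-ynoate | COC(=O)CC[C@@H](O)C#CCO[Si](C)(C)C(C)(C)C | intermediate
18 | methyl (4R)-4-acetoxy-7-[(tert-butyldimethylsilyl)oxy]hept-5-ynoate | COC(=O)CC[C@@H](OC(C)=O)C#CCO[Si](C)(C)C(C)(C)C | intermediate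
19 | methyl (4R)-4-acetoxy-7-hydroxyhept-5-ynoate | COC(=O)CC[C@@H](OC(C)=O)C#CCO | intermediate
20 | methyl (4R,5Z)-4-acetoxy-7-hydroxyhept-5-enoate | COC(=O)CC[C@@H](OC(C)=O)/C=C\CO | intermediate
21 | methyl (4R,5Z)-4-acetoxy-7-oxohept-5-enoate | COC(=O)CC[C@@H](OC(C)=O)/C=C\C=O | intermediate
22 | lithium enolate of 13 across C8–C9 (formed in the flask) | CC/C=C\C/C=C\C[C@]1(O[Si](C)(C)C)C=CC(O[Li])=C1 | intermediate
23 | lithium C7 aldolate of 13 and 21, C12 trimethylsilyl ether, epimers at C7 and C8 (formed in the flask) | CC/C=C\C/C=C\C[C@]1(O[Si](C)(C)C)C=CC(=O)C1C(O[Li])/C=C\[C@@H](CCC(=O)OC)OC(C)=O | intermediate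
24 | methyl (4R,5Z)-4-acetoxy-7-hydroxy-7-{(5S)-5-hydroxy-5-[(2Z,5Z)-octa-2,5-dien-1-yl]-2-oxocyclopent-3-en-1-yl}hept-5-enoate, epimers at C7 and C8 | CC/C=C\C/C=C\C[C@]1(O)C=CC(=O)C1C(O)/C=C\[C@@H](CCC(=O)OC)OC(C)=O | intermediate
25 | methyl (4R,5Z)-4,7-diacetoxy-7-{(5S)-5-hydroxy-5-[(2Z,5Z)-octa-2,5-dien-1-yl]-2-oxocyclopent-3-en-1-yl}hept-5-enoate, epimers at C7 and C8 (formed in the flask) | CC/C=C\C/C=C\C[C@]1(O)C=CC(=O)C1C(OC(C)=O)/C=C\[C@@H](CCC(=O)OC)OC(C)=O | intermediate
26 | methyl (4R,5Z,7E)-4-acetoxy-7-{(5S)-5-hydroxy-5-[(2Z,5Z)-octa-2,5-dien-1-yl]-2-oxocyclopent-3-en-1-ylidene}hept-5-enoate (formed in the flask) | CC/C=C\C/C=C\C[C@]1(O)C=CC(=O)/C1=C/C=C\[C@@H](CCC(=O)OC)OC(C)=O | intermediate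
27 | methyl (4R,5Z,7E)-4-acetoxy-7-{(5S)-5-acetoxy-5-[(2Z,5Z)-octa-2,5-dien-1-yl]-2-oxocyclopent-3-en-1-ylidene}hept-5-enoate (17,18-dehydro-clavulone I) | CC/C=C\C/C=C\C[C@]1(OC(C)=O)C=CC(=O)/C1=C/C=C\[C@@H](CCC(=O)OC)OC(C)=O | target

**Totals**

Total step count: 15
Longest linear sequence: 9 steps (steps 1 to 7, then 14 and 15)

**Steps most likely to fail**

Step 6 (Proposed new method). Water may solvate the ion pair so that the chiral anion no longer discriminates the two conrotatory modes, or ionization by the chiral acid may be too slow, leaving hydrolytic opening of the furan to the open-chain diketone as the main path. The fallback uses known chemistry and relays the C12 configuration from a purchased stereocenter; it sets out from 2 and comes back to the route at 12. Commercial (4S)-4-[(tert-butyldimethylsilyl)oxy]cyclopent-2-en-1-one F1 would be treated with propargyl bromide and Zn in THF/aqueous NH4Cl (Barbier reaction). Carbonyl addition anti to the silyloxy group should give (1R,4S)-4-[(tert-butyldimethylsilyl)oxy]-1-(prop-2-yn-1-yl)cyclopent-2-en-1-ol F2. Coupling of F2 with 2 (CuI, NaI, K2CO3, DMF) would give the skipped diyne (1R,4S)-4-[(tert-butyldimethylsilyl)oxy]-1-(octa-2,5-diyn-1-yl)cyclopent-2-en-1-ol F3. Lindlar semihydrogenation would give (1R,4S)-4-[(tert-butyldimethylsilyl)oxy]-1-[(2Z,5Z)-octa-2,5-dien-1-yl]cyclopent-2-en-1-ol F4, and Bu4NF in THF the diol (1R,4S)-1-[(2Z,5Z)-octa-2,5-dien-1-yl]cyclopent-2-ene-1,4-diol F5. MnO2 in CH2Cl2, which oxidizes only the secondary allylic alcohol, would then give 12.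

Step 15. The E1cB elimination may proceed with poor control of the C7=C8 geometry, the nucleophilic catalyst may isomerize the 5Z olefin by reversible conjugate addition, and acetylation of the hindered tertiary alcohol may stall. The fallback replaces aldol dehydration by olefination; it sets out from 13 and comes back at 26. Enolate 22 would be C-phosphinylated with ClP(OEt)2 and the phosphonite oxidized in air to diethyl {(5S)-5-[(2Z,5Z)-octa-2,5-dien-1-yl]-2-oxo-5-[(trimethylsilyl)oxy]cyclopent-3-en-1-yl}phosphonate F9. Horner–Wadsworth–Emmons reaction of F9 with 21 (LiCl, i-Pr2NEt, MeCN) should give the E-configured dienone methyl (4R,5Z,7E)-4-acetoxy-7-{(5S)-5-[(2Z,5Z)-octa-2,5-dien-1-yl]-2-oxo-5-[(trimethylsilyl)oxy]cyclopent-3-en-1-ylidene}hept-5-enoate F10 with no acetate elimination involved. HF·pyridine would free the tertiary alcohol 26, which is then acetylated on its own (Ac2O, Et3N, 4-(dimethylamino)pyridine) to 27.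

Step 14. Enal 21 may isomerize from Z to E before it is consumed, the enolate may add in conjugate fashion, and the aldol may cleave by retro-aldol reaction during the acidic work-up. The fallback carries the labile Z olefin as an alkyne and reveals it last; it sets out from 19 and 13 and comes back at 27. Dess–Martin oxidation of 19 would give methyl (4R)-4-acetoxy-7-oxohept-5-ynoate F6, which cannot isomerize. Addition of enolate 22 and the same acidic work-up would give methyl (4R)-4-acetoxy-7-hydroxy-7-{(5S)-5-hydroxy-5-[(2Z,5Z)-octa-2,5-dien-1-yl]-2-oxocyclopent-3-en-1-yl}hept-5-ynoate F7. Ac2O, Et3N and 4-(dimethylamino)pyridine would give methyl (4R,7E)-4-acetoxy-7-{(5S)-5-acetoxy-5-[(2Z,5Z)-octa-2,5-dien-1-yl]-2-oxocyclopent-3-en-1-ylidene}hept-5-ynoate F8. Lindlar semihydrogenation with quinoline, stopped after one equivalent of H2, should reduce only the conjugated triple bond and give the 5Z olefin of 27.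

**Further compounds**

F1 | step 6 | (4S)-4-[(tert-butyldimethylsilyl)oxy]cyclopent-2-en-1-one | O=C1C=C[C@@H](O[Si](C)(C)C(C)(C)C)C1
F2 | step 6 | (1R,4S)-4-[(tert-butyldimethylsilyl)oxy]-1-(prop-2-yn-1-yl)cyclopent-2-en-1-ol | C#CC[C@]1(O)C=C[C@@H](O[Si](C)(C)C(C)(C)C)C1
F3 | step 6 | (1R,4S)-4-[(tert-butyldimethylsilyl)oxy]-1-(octa-2,5-diyn-1-yl)cyclopent-2-en-1-ol | CCC#CCC#CC[C@]1(O)C=C[C@@H](O[Si](C)(C)C(C)(C)C)C1
F4 | step 6 | (1R,4S)-4-[(tert-butyldimethylsilyl)oxy]-1-[(2Z,5Z)-octa-2,5-dien-1-yl]cyclopent-2-en-1-ol | CC/C=C\C/C=C\C[C@]1(O)C=C[C@@H](O[Si](C)(C)C(C)(C)C)C1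
F5 | step 6 | (1R,4S)-1-[(2Z,5Z)-octa-2,5-dien-1-yl]cyclopent-2-ene-1,4-diol | CC/C=C\C/C=C\C[C@]1(O)C=C[C@@H](O)C1
F6 | step 14 | methyl (4R)-4-acetoxy-7-oxohept-5-ynoate | COC(=O)CC[C@@H](OC(C)=O)C#CC=O
F7 | step 14 | methyl (4R)-4-acetoxy-7-hydroxy-7-{(5S)-5-hydroxy-5-[(2Z,5Z)-octa-2,5-dien-1-yl]-2-oxocyclopent-3-en-1-yl}hept-5-ynoate | CC/C=C\C/C=C\C[C@]1(O)C=CC(=O)C1C(O)C#C[C@@H](CCC(=O)OC)OC(C)=O
F8 | step 14 | methyl (4R,7E)-4-acetoxy-7-{(5S)-5-acetoxy-5-[(2Z,5Z)-octa-2,5-dien-1-yl]-2-oxocyclopent-3-en-1-ylidene}hept-5-ynoate | CC/C=C\C/C=C\C[C@]1(OC(C)=O)C=CC(=O)/C1=C/C#C[C@@H](CCC(=O)OC)OC(C)=O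
F9 | step 15 | diethyl {(5S)-5-[(2Z,5Z)-octa-2,5-dien-1-yl]-2-oxo-5-[(trimethylsilyl)oxy]cyclopent-3-en-1-yl}phosphonate | CC/C=C\C/C=C\C[C@]1(O[Si](C)(C)C)C=CC(=O)C1P(=O)(OCC)OCC
F10 | step 15 | methyl (4R,5Z,7E)-4-acetoxy-7-{(5S)-5-[(2Z,5Z)-octa-2,5-dien-1-yl]-2-oxo-5-[(trimethylsilyl)oxy]cyclopent-3-en-1-ylidene}hept-5-enoate | CC/C=C\C/C=C\C[C@]1(O[Si](C)(C)C)C=CC(=O)/C1=C/C=C\[C@@H](CCC(=O)OC)OC(C)=O
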